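The target is compound 11. Ring atoms keep the numbering O1, C2 to C5 in every intermediate.

## Analysis of the target

- **Structure.** Target 11 is [(2S,3R,4S)-2-(3,4-dimethoxyphenyl)-4-hydroxyoxolan-3-yl]methyl 3,4-dimethoxybenzoate. It has one oxolane ring (O1, C2, C3, C4, C5). C2 carries a 3,4-dimethoxyphenyl group, C3 a CH2O-veratroyl arm, C4 a free hydroxyl, and C5 is an unsubstituted CH2.
- **Stereochemistry.** The SMILES places the three contiguous stereocentres C2, C3 and C4 so that all three substituents lie on one face of the ring. Equivalently, H-2, H-3 and H-4 all lie on the other face. The plan is built on this feature.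
- **Stability.** The all-cis array is the most crowded of the four diastereomers, so any equilibration at C2 or C3 leads away from it.
- **Sensitive groups.**
  - The benzylic C2–O1 bond is activated by the para methoxy group. Acid ionises it and epimerises C2.
  - The C4 hydroxyl and the ester are cis and 1,3-related, so base can cause acyl migration.
  - The ester does not survive hydride or hydroxide.
- **The difficulty.** Ring closures and additions that form a C–C or C–O bond at C2, C3 or C4 bring the new group in anti to its neighbour, which gives trans relationships. Enolate chemistry at C3 does the same through allylic 1,3-strain.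
- **The opening.** Only hydrogen delivered to one face of a flat ring gives the all-cis pattern as the natural kinetic result.

## Retrosynthetic reasoning

**11 back to 10, then to 8 and 9.** The acyl C–O bond of the ester is cut last. The ester is the group least compatible with reductions, and veratroyl chloride 9 is a catalogue reagent. O4 stays silylated in 10 and 8. Acylation then has only one hydroxyl to choose from, and the cis O4 cannot take part until the final buffered desilylation.

**8 back to 7.** The CH2OH arm at C3 is traced to an ethyl ester. No skeletal bond is cut. The ester is wanted earlier for three reasons: it activates C3 for ring construction, it stabilises the enol ether of the flat precursor against ionisation at C4, and it makes that precursor isolable.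

**7 back to 6 (key disconnection).** The C2–H and C3–H bonds are removed together, which leaves the C2=C3 double bond of 4,5-dihydrofuran 6. Two of the three stereocentres vanish, and what remains is an almost planar ring with the single stereocentre C4. The forward reaction must add two hydrogens syn, from the face opposite the C4 silyloxy group. That pushes the aryl group and the ester onto the face of the silyloxy group. The cut is made here because C3 must become sp3 only when C4 is already a carbinol. With a ketone at C4, the centre C3 would be part of a β-keto ester and would equilibrate to the 2,3-trans series.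

**6 back to 5 and 4.** The silyl group is removed and the C4–H bond is traced to the ketone of 3(2H)-furanone 4. Compound 4 is achiral and flat, and it already holds every carbon and oxygen of the ring part. The forward reaction is a catalytic enantioselective 1,2-reduction. It is the only step in which absolute configuration is created by a reagent.

**4 back to 3, then to 1 and 2.** The ring is cut at C3–C4 and O1–C5. This gives β-keto ester 1 (C2, C3, the aryl group and the future CH2O carbon) and chloroacetyl chloride 2 (C4 and C5). In the forward sense, C-acylation gives triketone 3, and its aroyl enolate oxygen closes the ring on the CH2Cl carbon in the same flask.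

## Alternatives that were turned down

**Alternative 1:** the textbook route.
- *Disconnection:* C2–C3 by an aldol reaction and O1–C5 by etherification.
- *Forward:* an auxiliary-controlled anti-aldol addition of a but-3-enoyl enolate to the aryl aldehyde, then reductive removal of the auxiliary, would give diol A1. Epoxidation of the vinyl group would give epoxide A2. The benzylic hydroxyl would then open the terminal epoxide carbon (5-endo-tet).
- *Why turned down:*
  - The three stereocentres come from three unrelated events.
  - The 2,3-cis ring relationship requires the anti aldol series. That series is less general, and the dienolate can also react at its γ-carbon.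
  - C4 is created on a monosubstituted vinyl group of an acyclic chain, where neither substrate nor reagent control is strong.
  - Three hydroxyls of similar reactivity must be told apart by protecting groups.
  - The acid that promotes the 5-endo opening can ionise the electron-rich benzylic alcohol.
  - The count would be near ten steps.

**Alternative 2:** a dynamic kinetic resolution.
- *Disconnection:* O1–C2 and C3–C4. An oxa-Michael/Dieckmann annulation of a glycolate ester with a cinnamate ester would give keto ester A3 in one step as a mixture of stereoisomers.
- *Forward key step:* asymmetric transfer hydrogenation or a ketoreductase would funnel A3 into hydroxy ester A4.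
- *Why turned down:*
  - Only C3 of A3 is labile. C2 could invert only by retro-oxa-Michael opening, the reverse of a 5-endo-trig closure.
  - In that opening the breaking C2–O1 bond lies close to the nodal plane of the enolate. The enolate is highly stabilised and the leaving group is an alkoxide.
  - C2 would therefore be resolved rather than funnelled, and half of the material would be lost.
  - The keto ester rests in the 2,3-trans form, and hydride enters anti to the ester. The natural outlet is the 2,3-trans-3,4-cis isomer, not all-cis A4.

**Alternative 3:** a skeletal rearrangement.
- *Disconnection:* C2–C3.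
- *Forward key step:* a Lewis-acid-induced [1,3] O-to-C ring contraction of seven-membered vinyl acetal A5. Ionisation of the acetal gives an oxocarbenium ion tethered to a Z-enolate, and 5-(enolexo)-endo-trig closure would give aldehyde A6.
- *Why turned down:*
  - Allylic 1,3-strain in the Z-enolate puts H-4 in the enolate plane and the silyloxy group anti to the tether. The formyl group should therefore end up trans to O4.
  - Even if A6 formed, it is an aldehyde with an acidic C3–H flanked by two β-leaving groups. It would epimerise or eliminate.
  - A5 itself needs an acetalisation, an epoxidation, an enantioselective desymmetrising epoxide-to-allylic-alcohol isomerisation and a silylation. The precursor would cost more than the key step wins.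

Key step: step 4

Remark: the stereodescriptors of the SMILES are read literally as the all-cis (2S,3R,4S) oxolane. Compounds 1, 2 and 9 are taken as catalogue chemicals.

## Route

Step 1
Reactants: 1 ethyl 3-(3,4-dimethoxyphenyl)-3-oxopropanoate; 2 chloroacetyl chloride
Product: 4 ethyl 2-(3,4-dimethoxyphenyl)-4-oxo-4,5-dihydrofuran-3-carboxylate, via chloroacetylated keto ester 3 (not isolated)
Conditions: MgCl2, pyridine, CH2Cl2, 0 °C to rt; then Et3N, rt
Reagents that add atoms: none
Why: Magnesium-chelate (soft enolisation) C-acylation of a β-keto ester by an acid chloride gives 3, whose aroyl enolate oxygen then displaces the primary chloride (5-exo-tet O-alkylation), the classical entry to 3(2H)-furanone-4-carboxylates. C-alkylation would need a cyclopropanone and closure through the ester oxygen a ketene acetal, so the aroyl oxygen should win; no stereocentre is formed.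

Step 2
Reactants: 4 ethyl 2-(3,4-dimethoxyphenyl)-4-oxo-4,5-dihydrofuran-3-carboxylate
Product: 5 ethyl (4S)-2-(3,4-dimethoxyphenyl)-4-hydroxy-4,5-dihydrofuran-3-carboxylate
Conditions: (S)-Me-CBS oxazaborolidine (15 mol %), BH3·SMe2, THF, −20 °C; MeOH quench, pH 7 buffer
Reagents that add atoms: none
Why: Corey–Bakshi–Shibata reduction: the ketone oxygen binds the ring boron anti to the larger flank (sp2 C3 with its coplanar ester) and syn to the small OCH2 flank, so hydride should reach the Re face of C4 and give the 4S alcohol. Attack is 1,2 because C2 is deactivated by O1 and the aryl donor, and the neutral quench keeps the acid-labile allylic alcohol from dehydrating.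

Step 3
Reactants: 5 ethyl (4S)-2-(3,4-dimethoxyphenyl)-4-hydroxy-4,5-dihydrofuran-3-carboxylate
Product: 6 ethyl (4S)-4-[(tert-butyldimethylsilyl)oxy]-2-(3,4-dimethoxyphenyl)-4,5-dihydrofuran-3-carboxylate
Conditions: TBSCl, imidazole, DMF, rt
Reagents that add atoms: tert-butyldimethylsilyl chloride (TBSCl), CC(C)(C)[Si](C)(C)Cl
Why: Imidazole-promoted silylation of a secondary alcohol under mildly basic conditions, which the acid-sensitive enol ether tolerates; C4 is untouched. The bulky group is the steric control element of step 4 and later keeps O4 out of the acylation.

Step 4
Reactants: 6 ethyl (4S)-4-[(tert-butyldimethylsilyl)oxy]-2-(3,4-dimethoxyphenyl)-4,5-dihydrofuran-3-carboxylate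
Product: 7 ethyl (2S,3S,4S)-4-[(tert-butyldimethylsilyl)oxy]-2-(3,4-dimethoxyphenyl)oxolane-3-carboxylate (all-cis)
Conditions: H2 (30 bar), 5% Rh/Al2O3, EtOAc, rt
Reagents that add atoms: none
Why: This is a heterogeneous hydrogenation of a cyclic enol ether, the reaction type used on 1-aryl glycals and on 4,5-dihydrofuran-3-carboxylates: the alkene binds to the metal surface with one face and both hydrogens are passed to that face in turn, so the addition is syn. No ring is closed; the bonds formed are C2–H and C3–H. The dihydrofuran ring of 6 is almost flat and its only out-of-plane group is the C4 silyloxy group, which stands pseudoaxially over one face next to C3, so the molecule should adsorb through the opposite face. C3 is thus controlled by 1,2-induction from C4 (H-3 enters anti to the silyloxy group and the ester is pushed syn to it), and C2 is tied to C3 by the syn mechanism (H-2 on the face of H-3, the aryl group on the face of the ester). The all-cis (2S,3S,4S) array, the least stable isomer, is therefore the kinetic outcome, and C3 never sits next to a ketone that could epimerise it. The step needs chemoselectivity for the tetrasubstituted C=C over the allylic C4–O bond, the benzylic C2–O1 bond of the product and the dimethoxyphenyl ring. Rhodium on alumina in a neutral aprotic solvent has little tendency to hydrogenolysis, the ester at C3 disfavours ionisation at C4, and the run is stopped after one equivalent of H2.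

Step 5
Reactants: 7 ethyl (2S,3S,4S)-4-[(tert-butyldimethylsilyl)oxy]-2-(3,4-dimethoxyphenyl)oxolane-3-carboxylate
Product: 8 [(2S,3S,4S)-4-[(tert-butyldimethylsilyl)oxy]-2-(3,4-dimethoxyphenyl)oxolan-3-yl]methanol
Conditions: iBu2AlH, CH2Cl2, −78 °C to −20 °C; aq. potassium sodium tartrate
Reagents that add atoms: none
Why: Ester-to-alcohol reduction with a non-basic aluminium hydride at low temperature; C3 is not enolised, so epimerisation, β-elimination of O1 or of the silyloxy group and O-to-O silyl migration through a free alkoxide should all stay out.

Step 6
Reactants: 8 [(2S,3S,4S)-4-[(tert-butyldimethylsilyl)oxy]-2-(3,4-dimethoxyphenyl)oxolan-3-yl]methanol; 9 3,4-dimethoxybenzoyl chloride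
Product: 10 [(2S,3S,4S)-4-[(tert-butyldimethylsilyl)oxy]-2-(3,4-dimethoxyphenyl)oxolan-3-yl]methyl 3,4-dimethoxybenzoate
Conditions: Et3N, DMAP (cat.), CH2Cl2, 0 °C to rt
Reagents that add atoms: none
Why: DMAP-catalysed acylation of the only free hydroxyl by the acid chloride; the regiochemistry is fixed by the silyl ether at O4 and no stereocentre is involved.

Step 7
Reactants: 10 [(2S,3S,4S)-4-[(tert-butyldimethylsilyl)oxy]-2-(3,4-dimethoxyphenyl)oxolan-3-yl]methyl 3,4-dimethoxybenzoate
Product: 11 [(2S,3R,4S)-2-(3,4-dimethoxyphenyl)-4-hydroxyoxolan-3-yl]methyl 3,4-dimethoxybenzoate (target)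
Conditions: Bu4NF, AcOH (1:1), THF, 0 °C to rt
Reagents that add atoms: none
Why: Fluoride-induced Si–O cleavage driven by the strong Si–F bond. The acetic acid buffer avoids a free C4 alkoxide (acyl migration) and is too weak to ionise the benzylic C2–O1 bond, so all three stereocentres persist; the descriptor at C3 changes from S to R only because the priority of C4 drops when silicon leaves.

## Compound list

1 | ethyl 3-(3,4-dimethoxyphenyl)-3-oxopropanoate | CCOC(=O)CC(=O)c1ccc(OC)c(OC)c1 | starting material
2 | chloroacetyl chloride | ClCC(Cl)=O | starting material
3 | ethyl 4-chloro-2-(3,4-dimethoxybenzoyl)-3-oxobutanoate | CCOC(=O)C(C(=O)CCl)C(=O)c1ccc(OC)c(OC)c1 | intermediate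
4 | ethyl 2-(3,4-dimethoxyphenyl)-4-oxo-4,5-dihydrofuran-3-carboxylate | CCOC(=O)C1=C(OCC1=O)c1ccc(OC)c(OC)c1 | intermediate
5 | ethyl (4S)-2-(3,4-dimethoxyphenyl)-4-hydroxy-4,5-dihydrofuran-3-carboxylate | CCOC(=O)C1=C(OC[C@H]1O)c1ccc(OC)c(OC)c1 | intermediate
6 | ethyl (4S)-4-[(tert-butyldimethylsilyl)oxy]-2-(3,4-dimethoxyphenyl)-4,5-dihydrofuran-3-carboxylate | CCOC(=O)C1=C(OC[C@H]1O[Si](C)(C)C(C)(C)C)c1ccc(OC)c(OC)c1 | intermediate
7 | ethyl (2S,3S,4S)-4-[(tert-butyldimethylsilyl)oxy]-2-(3,4-dimethoxyphenyl)oxolane-3-carboxylate | CCOC(=O)[C@@H]1[C@H](O[Si](C)(C)C(C)(C)C)CO[C@@H]1c1ccc(OC)c(OC)c1 | intermediate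
8 | [(2S,3S,4S)-4-[(tert-butyldimethylsilyl)oxy]-2-(3,4-dimethoxyphenyl)oxolan-3-yl]methanol | OC[C@@H]1[C@H](O[Si](C)(C)C(C)(C)C)CO[C@@H]1c1ccc(OC)c(OC)c1 | intermediate
9 | 3,4-dimethoxybenzoyl chloride | COc1ccc(C(Cl)=O)cc1OC | starting material
10 | [(2S,3S,4S)-4-[(tert-butyldimethylsilyl)oxy]-2-(3,4-dimethoxyphenyl)oxolan-3-yl]methyl 3,4-dimethoxybenzoate | COc1ccc(C(=O)OC[C@@H]2[C@H](O[Si](C)(C)C(C)(C)C)CO[C@@H]2c2ccc(OC)c(OC)c2)cc1OC | intermediate
11 | [(2S,3R,4S)-2-(3,4-dimethoxyphenyl)-4-hydroxyoxolan-3-yl]methyl 3,4-dimethoxybenzoate | COc1ccc(C(=O)OC[C@@H]2[C@H](O)CO[C@@H]2c2ccc(OC)c(OC)c2)cc1OC | target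

## Step count and risks

Total step count: 7. Longest linear sequence: 7 steps (1 to 11).

**Key step (step 4).** The most likely failure is slow uptake of hydrogen, because the double bond is tetrasubstituted and polarised by O1 and the ester. Forcing conditions would then invite four side processes:
- saturation of the dimethoxyphenyl ring;
- hydrogenolysis of the allylic C4–O bond;
- hydrogenolysis of the benzylic C2–O1 bond of the product;
- loss of silanol with aromatisation of the ring.

Leakage through the face that carries the silyloxy group is the lesser concern. The fallback changes from steric control on a surface to a hydroxyl-directed homogeneous hydrogenation. It sets out from 6. Reduction of the ester with iBu2AlH (CH2Cl2, −78 °C) gives the primary allylic alcohol F1. Its double bond is now electron-rich and carries a binding group, and it is hydrogenated with [Ir(cod)(PCy3)(py)]PF6 under H2 (1 bar) in CH2Cl2. The CH2OH group lies in the ring plane and could bring iridium to either face, but the silyloxy group leaves only the face anti to it. The same all-cis array should therefore result. The product is 8, where the fallback rejoins the route, and step 5 is no longer needed.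

**Step 2.** Three things may go wrong:
- Enantioselectivity may be modest, because both flanks of the ketone lie in one plane and the ester oxygen may compete for boron.
- The reduction may be sluggish, because the ketone is part of a vinylogous ester.
- The allylic alcohol may dehydrate or ionise on work-up and chromatography.

The fallback builds the carbinol by C–C bond formation and takes the enantiomer by an enzyme. It sets out from 1. An interrupted Feist–Bénary reaction with aqueous chloroacetaldehyde and Et3N (aldol at C3–C4, then O-alkylation at O1–C5) gives the racemic hydroxydihydrofuran F2. Acetylation with Candida antarctica lipase B and vinyl acetate in MTBE should follow the usual size rule for secondary alcohols (large C3 flank, small C5 flank). It should convert the S enantiomer into the acetate F3 and leave the R alcohol F4. F4 can be oxidised with MnO2 back to 4 and recycled. Mild methanolysis of F3 (K2CO3, MeOH, 0 °C) gives 5, where the route is rejoined.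

**Step 1.** O-acylation of the enolate may compete with C-acylation. Pyridine may consume 2 by ketene formation or N-alkylation. Part of the material may close through the ester oxygen. The fallback forms the other bond to C3 and sets out from 9. The magnesium enolate of commercial ethyl 4-chloroacetoacetate (MgCl2, pyridine, CH2Cl2) is aroylated by 9. The C2–C3 bond is made instead of the C3–C4 bond, and the less sensitive acid chloride is used. The product is the same triketone 3, which closes to 4 with Et3N. This fallback makes no compound outside the list (F0).

**Step 7.** The silyl ether sits in the crowded all-cis environment, so cleavage may be slow. Longer times or more basic fluoride invite acyl migration to O4. More acidic fluoride sources invite ionisation at C2 and epimerisation. The fallback changes the order of events and sets out from 8. Desilylation at the ester-free stage (Bu4NF, THF) gives the diol F5. Its primary hydroxyl is then acylated selectively with one equivalent of 9 (2,4,6-collidine, CH2Cl2, −40 °C). The primary position is favoured both kinetically and, through acyl migration, thermodynamically. The product is 11.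

## Further compounds

F1 | step 4 | [(4S)-4-[(tert-butyldimethylsilyl)oxy]-2-(3,4-dimethoxyphenyl)-4,5-dihydrofuran-3-yl]methanol | OCC1=C(OC[C@H]1O[Si](C)(C)C(C)(C)C)c1ccc(OC)c(OC)c1
F2 | step 2 | ethyl 2-(3,4-dimethoxyphenyl)-4-hydroxy-4,5-dihydrofuran-3-carboxylate (racemic) | CCOC(=O)C1=C(OCC1O)c1ccc(OC)c(OC)c1
F3 | step 2 | ethyl (4S)-4-acetoxy-2-(3,4-dimethoxyphenyl)-4,5-dihydrofuran-3-carboxylate | CCOC(=O)C1=C(OC[C@H]1OC(C)=O)c1ccc(OC)c(OC)c1
F4 | step 2 | ethyl (4R)-2-(3,4-dimethoxyphenyl)-4-hydroxy-4,5-dihydrofuran-3-carboxylate | CCOC(=O)C1=C(OC[C@@H]1O)c1ccc(OC)c(OC)c1
F0 | step 1 | none | none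
F5 | step 7 | (3S,4R,5S)-5-(3,4-dimethoxyphenyl)-4-(hydroxymethyl)oxolan-3-ol | OC[C@@H]1[C@H](O)CO[C@@H]1c1ccc(OC)c(OC)c1
A1 | alternative 1 | (1S,2S)-1-(3,4-dimethoxyphenyl)-2-ethenylpropane-1,3-diol | OC[C@@H]([C@H](O)c1ccc(OC)c(OC)c1)C=C
A2 | alternative 1 | (1S,2S)-1-(3,4-dimethoxyphenyl)-2-[(2S)-oxiran-2-yl]propane-1,3-diol | OC[C@@H]([C@H](O)c1ccc(OC)c(OC)c1)[C@H]1CO1
A3 | alternative 2 | methyl 2-(3,4-dimethoxyphenyl)-4-oxooxolane-3-carboxylate (mixture of stereoisomers) | COC(=O)C1C(=O)COC1c1ccc(OC)c(OC)c1
A4 | alternative 2 | methyl (2S,3R,4S)-2-(3,4-dimethoxyphenyl)-4-hydroxyoxolane-3-carboxylate | COC(=O)[C@@H]1[C@H](O)CO[C@@H]1c1ccc(OC)c(OC)c1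
A5 | alternative 3 | (5S)-5-[(tert-butyldimethylsilyl)oxy]-2-(3,4-dimethoxyphenyl)-4,5-dihydro-1,3-dioxepine (either acetal epimer) | COc1ccc(C2OC[C@@H](O[Si](C)(C)C(C)(C)C)C=CO2)cc1OC
A6 | alternative 3 | (2S,3S,4S)-4-[(tert-butyldimethylsilyl)oxy]-2-(3,4-dimethoxyphenyl)oxolane-3-carbaldehyde | O=C[C@@H]1[C@H](O[Si](C)(C)C(C)(C)C)CO[C@@H]1c1ccc(OC)c(OC)c1
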